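The cyclohexane ring (C5–C10) is cut at C6–C7: the C6 oxygen lies β to C8, so with C8 as a carbonyl this bond is that of an intramolecular aldol addition. A Ferrier carbocyclisation with catalytic Hg(OCOCF3)2 does this in one operation. It converts a pyranoid enol acetal into the cyclohexanone, creating C6–C7, the carbocycle and the C6 and C7 stereocentres, while C5, C9 and C10 are carried over intact. The precursor is a 2-methoxy-6-alkylidene tetrahydropyran whose ring oxygen joins acetal carbon C6 to enol-ether carbon C8 (exocyclic C8=C7–CH2CH2OPMB), with C5 isopropenyl, C10 methyl/vinyl and C9 OTBS in place.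

Key step: step 12

Remark: labels are C5–C10 for the cyclohexane, C1=C2 and methyl C14 on C10, C4(=C3)–C15 on C5, and C11(=C13)–C12 on C7; β is the ring face of the C10 methyl; descriptors on open-chain and carbocyclic intermediates use these labels; PMB = 4-methoxybenzyl, TBS = tert-butyldimethylsilyl, TES = triethylsilyl.
Assumption: (R)-BINAP is taken to deliver (4R)-3, by analogy with the sense found for cyclic enones and unsaturated δ-lactones; were it opposite, (S)-BINAP would be used.
Assumption: enol acetal 20 is used as its anomer mixture, since C6 becomes trigonal in step 12; sulfoxide 8 is a mixture at sulfur.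

Step 1
Reactants: 1 furan-2(5H)-one; 2 4,4,5,5-tetramethyl-2-(prop-1-en-2-yl)-1,3,2-dioxaborolane
Product: 3 (4R)-4-(prop-1-en-2-yl)oxolan-2-one
Conditions: [Rh(cod)Cl]2 (2.5 mol%), (R)-BINAP (6 mol%), KOH (10 mol%), dioxane/H2O 10:1, 50 °C
Reagents that add atoms: none
Why: Rhodium-catalysed asymmetric conjugate addition of an alkenylboronate to a butenolide (Hayashi–Miyaura reaction) should insert the enoate into the alkenyl–rhodium bond of the (R)-BINAP complex on one enantioface, which sets C5.

Step 2
Reactants: 3 (4R)-4-(prop-1-en-2-yl)oxolan-2-one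
Product: 5 (3S,4R)-3-methyl-4-(prop-1-en-2-yl)oxolan-2-one, via lithium enolate 4 (not isolated)
Conditions: LiN(i-Pr)2, THF, −78 °C; MeI, −78 to −40 °C
Reagents that add atoms: iodomethane, CI
Why: Kinetic lactone enolate alkylation should occur anti to the neighbouring isopropenyl group (trans product); the new centre is flattened again in step 3, so only clean mono-methylation matters.

Step 3
Reactants: 5 (3S,4R)-3-methyl-4-(prop-1-en-2-yl)oxolan-2-one; 6 phenyl vinyl sulfoxide
Product: 8 (3S,4S)-3-methyl-3-[2-(phenylsulfinyl)ethyl]-4-(prop-1-en-2-yl)oxolan-2-one, via lithium enolate 7 (not isolated)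
Conditions: LiN(i-Pr)2, THF, −78 °C; 6, −78 to 0 °C; aq. NH4Cl
Reagents that add atoms: none
Why: Michael addition of the tetrasubstituted enolate to the vinyl sulfoxide, used as a vinyl cation equivalent, should again occur anti to the isopropenyl group, which fixes quaternary C10 with the two-carbon arm trans and the methyl cis to isopropenyl.

Step 4
Reactants: 8 (3S,4S)-3-methyl-3-[2-(phenylsulfinyl)ethyl]-4-(prop-1-en-2-yl)oxolan-2-one
Product: 9 (3S,4S)-3-ethenyl-3-methyl-4-(prop-1-en-2-yl)oxolan-2-one
Conditions: NaHCO3, xylenes, 135 °C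
Reagents that add atoms: none
Why: Thermal syn-elimination of the sulfoxide can only take a hydrogen from the CH2 attached to quaternary C10, so it should unveil the C1=C2 vinyl group without touching a stereocentre.

Step 5
Reactants: 10 but-3-yn-1-ol
Product: 11 1-[(but-3-yn-1-yloxy)methyl]-4-methoxybenzene
Conditions: NaH, PMBCl, Bu4NI (cat.), THF/DMF, 0 °C to rt
Reagents that add atoms: 4-methoxybenzyl chloride, COc1ccc(CCl)cc1
Why: Williamson etherification of the primary alkoxide; the alkyne C–H is not deprotonated under these conditions.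

Step 6
Reactants: 9 (3S,4S)-3-ethenyl-3-methyl-4-(prop-1-en-2-yl)oxolan-2-one; 11 1-[(but-3-yn-1-yloxy)methyl]-4-methoxybenzene
Product: 14 (5S,10S)-hydroxy ynone (C6 CH2OH; C9 ketone; C8≡C7–CH2CH2OPMB), via lithium acetylide 12 (not isolated), via lithium lactolate 13 (not isolated)
Conditions: 11, n-BuLi, THF, −78 °C; then 9, −78 to −30 °C; aq. NH4Cl
Reagents that add atoms: none
Why: Acetylide addition to the lactone carbonyl should stop at the tetrahedral lithium lactolate at low temperature, and work-up releases the C9 ynone (in equilibrium with its lactol) carrying C8, C7, C11 and C12.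

Step 7
Reactants: 14 (5S,10S)-hydroxy ynone
Product: 15 (5S,9S,10S)-ynediol
Conditions: RuCl[(S,S)-TsDPEN](p-cymene) (3 mol%), KOH (3 mol%), i-PrOH, rt
Reagents that add atoms: none
Why: Noyori asymmetric transfer hydrogenation of an α,β-acetylenic ketone is catalyst-controlled (the alkynyl group takes the place of the unsaturated substituent in the (S,S)-TsDPEN transition state), so it should give the (9S)-carbinol whatever the bias of the adjacent quaternary centre and leave the alkyne and alkenes untouched.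

Step 8
Reactants: 15 (5S,9S,10S)-ynediol
Product: 16 (5S,9S,10S)-bis-TBS ether
Conditions: TBSOTf, 2,6-lutidine, CH2Cl2, −78 to 0 °C
Reagents that add atoms: tert-butyldimethylsilyl trifluoromethanesulfonate, CC(C)(C)[Si](C)(C)OS(=O)(=O)C(F)(F)F
Why: Silylation with the silyl triflate should protect both hydroxyls, the hindered propargylic C9–OH included.

Step 9
Reactants: 16 (5S,9S,10S)-bis-TBS ether
Product: 17 (5S,9S,10S)-primary alcohol (C6 CH2OH; C9 OTBS)
Conditions: HF·pyridine, pyridine, THF, 0 °C
Reagents that add atoms: none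
Why: Fluoride-mediated desilylation is much faster at the primary silyl ether than at the secondary ether flanked by the quaternary carbon, so only C6–OH should be freed.

Step 10
Reactants: 17 (5S,9S,10S)-primary alcohol
Product: 18 (5S,9S,10S)-aldehyde (C6 CHO)
Conditions: Dess–Martin periodinane, NaHCO3, CH2Cl2, 0 °C
Reagents that add atoms: none
Why: Buffered Dess–Martin oxidation gives the α-branched β,γ-unsaturated aldehyde under non-basic conditions that should preserve C5; the aldehyde is used crude.

Step 11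
Reactants: 18 (5S,9S,10S)-aldehyde
Product: 20 (3S,4S,5S,6Z)-5-(TBS-oxy)-4-ethenyl-2-methoxy-6-[3-(PMB-oxy)propylidene]-4-methyl-3-(prop-1-en-2-yl)oxane, via methyl hemiacetal 19 (not isolated)
Conditions: Pd(OAc)2 (5 mol%), MeOH (3 equiv), 1,4-dioxane, rt
Reagents that add atoms: methanol, CO
Why: Palladium diacetate serves as Lewis acid for hemiacetal formation and as π-acid for the alkyne, so the hemiacetal oxygen should add 6-exo-dig by anti-oxypalladation and protodepalladation should give the Z enol acetal (alkoxy-cyclisation of an acetylenic aldehyde).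

Step 12
Reactants: 20 (3S,4S,5S,6Z)-enol acetal
Product: 22 (5S,6S,7S,9S,10S)-cyclohexanone (C8 ketone; C6 OH; C7 CH2CH2OPMB; C5 isopropenyl; C10 methyl/vinyl; C9 OTBS), via α-mercurio keto aldehyde 21 (not isolated)
Conditions: Hg(OCOCF3)2 (10 mol%), acetone/H2O 4:1, 0 °C to rt
Reagents that add atoms: water, O
Why: Divalent mercury adds to the electron-rich exocyclic enol ether at C7 and water to C8 (oxymercuration); the hemiketal opens to the C8 ketone, the C6 hemiacetal loses methanol to the aldehyde, and the α-mercurio ketone 21 adds through C7 to C6 in an intramolecular aldol that releases the mercury salt again. This is the Ferrier carbocyclisation known for 6-substituted hex-5-enopyranosides, which gives β-hydroxycyclohexanones. The carbocycle closes in a 6-(enolendo)-exo-trig mode. C7 lies α to the ketone and should settle with its side chain equatorial (β); C6 is set in a mercury-bridged chair with the C5 isopropenyl and C7 chain equatorial and the aldehyde oxygen axial, which gives the 6β-hydroxyl, although the syn-axial C10 methyl makes this the least certain element. The step needs chemoselectivity for the enol ether over the isopropenyl and vinyl groups, secured by its far higher nucleophilicity and by the reversibility of alkene oxymercuration at catalytic loading, and enolate formation at C7 and not C9, secured by the position of mercury; the near-neutral medium should spare C5 of the transient aldehyde and avoid β-elimination.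

Step 13
Reactants: 22 (5S,6S,7S,9S,10S)-cyclohexanone
Product: 24 (5S,6S,7S,8R,9S,10S)-6,8-diol, via alkoxyborohydride 23 (not isolated)
Conditions: Me4NBH(OAc)3, AcOH/MeCN 1:1, −30 to −20 °C
Reagents that add atoms: none
Why: Hydroxyl-directed reduction (Evans–Saksena reduction): ligand exchange at the axial C6–OH gives alkoxyborohydride 23, which delivers hydride intramolecularly to the β-face of C8 and so should give the equatorial 8α-alcohol anti to C6–OH.

Step 14
Reactants: 24 (5S,6S,7S,8R,9S,10S)-6,8-diol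
Product: 25 C8 triethylsilyl ether (C6 OH free)
Conditions: TESCl, imidazole, CH2Cl2, −20 °C
Reagents that add atoms: chlorotriethylsilane, CC[Si](Cl)(CC)CC
Why: Silylation under mild conditions should select the equatorial C8 hydroxyl over the axial C6 hydroxyl, which is flanked by two substituents and syn-axial to the C10 methyl.

Step 15
Reactants: 25 C8 triethylsilyl ether; 26 angelic acid
Product: 28 C6 angelate (C8 OTES; C9 OTBS; C12 OPMB), via mixed anhydride 27 (not isolated)
Conditions: 26, 2,4,6-Cl3C6H2COCl, Et3N, toluene, rt; then 25, 80 °C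
Reagents that add atoms: none
Why: Yamaguchi esterification through the mixed anhydride, run without DMAP to avoid Z-to-E isomerisation, should acylate the remaining C6 hydroxyl with the angelate geometry retained.

Step 16
Reactants: 28 C6 angelate
Product: 29 C12 primary alcohol
Conditions: DDQ, CH2Cl2/pH 7 buffer, 0 °C
Reagents that add atoms: none
Why: Oxidative cleavage of the 4-methoxybenzyl ether by DDQ proceeds by hydride abstraction at the electron-rich benzylic position and should spare the silyl ethers, the enoate and the alkenes.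

Step 17
Reactants: 29 C12 primary alcohol
Product: 30 C12 aldehyde
Conditions: Dess–Martin periodinane, NaHCO3, CH2Cl2, 0 °C to rt
Reagents that add atoms: none
Why: Dess–Martin oxidation of the primary alcohol to the aldehyde under neutral conditions.

Step 18
Reactants: 30 C12 aldehyde
Product: 32 α-methylene aldehyde (C11=C13; C12 CHO), via Mannich base 31 (not isolated)
Conditions: CH2=NMe2+ I−, Et3N, CH2Cl2, rt
Reagents that add atoms: N,N-dimethylmethyleneiminium iodide, C=[N+](C)C.[I-]
Why: Mannich reaction of the aldehyde with the iminium salt followed by loss of dimethylamine (α-methylenation of an aldehyde) installs C13 without strong base, so the angelate and silyl ethers should be unaffected.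

Step 19
Reactants: 32 α-methylene aldehyde
Product: 33 acrylic acid (C12 CO2H)
Conditions: NaClO2, NaH2PO4, 2-methylbut-2-ene, t-BuOH/H2O, 0 °C
Reagents that add atoms: sodium chlorite, [Na+].[O-]Cl=O
Why: Pinnick oxidation converts the enal into the acrylic acid, and 2-methylbut-2-ene scavenges hypochlorous acid so that the other alkenes are protected.

Step 20
Reactants: 33 acrylic acid
Product: 35 α-methylene γ-lactone (C8–O–C12; C9 OH; C6 angelate), via dihydroxy acid 34 (not isolated)
Conditions: HF·pyridine, THF, 0 to 40 °C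
Reagents that add atoms: none
Why: Fluoride cleaves both silyl ethers, and the freed equatorial C8 hydroxyl should close the trans-fused lactone with the neighbouring equatorial acrylic acid under the acidic conditions, since C9–OH lies on the opposite ring face and cannot lactonise.

Step 21
Reactants: 35 α-methylene γ-lactone
Product: 36 C15 allylic alcohol
Conditions: SeO2 (0.5 equiv), t-BuOOH, CH2Cl2, rt
Reagents that add atoms: tert-butyl hydroperoxide, CC(C)(C)OO; selenium dioxide, O=[Se]=O
Why: Riley allylic oxidation (ene reaction then [2,3]-sigmatropic shift) should select the methyl group of the isopropenyl unit, the only electron-rich alkene with allylic hydrogens, because the conjugated alkenes are deactivated and the vinyl group has no allylic hydrogen.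

Step 22
Reactants: 36 C15 allylic alcohol
Product: 37 C15 enal
Conditions: MnO2, CH2Cl2, rt
Reagents that add atoms: none
Why: Manganese dioxide oxidises only the allylic primary alcohol, giving the C15 enal and leaving the secondary C9 hydroxyl.

Step 23
Reactants: 37 C15 enal
Product: 38 CNP0113462.3
Conditions: VO(acac)2 (5 mol%), t-BuOOH, CH2Cl2, 0 °C to rt
Reagents that add atoms: tert-butyl hydroperoxide, CC(C)(C)OO
Why: Hydroxyl-directed epoxidation: the vanadate ester of the axial C9–OH can reach only the homoallylic C1=C2 vinyl group, and a chair-like transition state with C2 turned away from C9 should deliver oxygen to the face that gives the (1R)-epoxide, while the conjugated alkenes are inert to the electrophilic peroxide.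

Compound list
1 | furan-2(5H)-one | O=C1OCC=C1 | starting material
2 | 4,4,5,5-tetramethyl-2-(prop-1-en-2-yl)-1,3,2-dioxaborolane (isopropenylboronic acid pinacol ester) | CC(=C)B1OC(C)(C)C(C)(C)O1 | starting material
3 | (4R)-4-(prop-1-en-2-yl)oxolan-2-one | O=C1C[C@H](C(C)=C)CO1 | intermediate
4 | lithium enolate of 3 (not isolated) | [Li]OC1=C[C@H](C(C)=C)CO1 | intermediate
5 | (3S,4R)-3-methyl-4-(prop-1-en-2-yl)oxolan-2-one | O=C1[C@@H](C)[C@H](C(C)=C)CO1 | intermediate
6 | phenyl vinyl sulfoxide, (ethenylsulfinyl)benzene | C=CS(=O)c1ccccc1 | starting material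
7 | lithium enolate of 5 (not isolated) | [Li]OC1=C(C)[C@H](C(C)=C)CO1 | intermediate
8 | (3S,4S)-3-methyl-3-[2-(phenylsulfinyl)ethyl]-4-(prop-1-en-2-yl)oxolan-2-one, mixture at sulfur | O=C1[C@@](C)(CCS(=O)c2ccccc2)[C@H](C(C)=C)CO1 | intermediate
9 | (3S,4S)-3-ethenyl-3-methyl-4-(prop-1-en-2-yl)oxolan-2-one | O=C1[C@@](C)(C=C)[C@H](C(C)=C)CO1 | intermediate
10 | but-3-yn-1-ol | C#CCCO | starting material
11 | 1-[(but-3-yn-1-yloxy)methyl]-4-methoxybenzene | C#CCCOCc1ccc(OC)cc1 | intermediate
12 | lithium acetylide of 11 (not isolated) | [Li]C#CCCOCc1ccc(OC)cc1 | intermediate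
13 | lithium lactolate from addition of 12 to 9 (not isolated) | [Li]OC1(C#CCCOCc2ccc(OC)cc2)OC[C@@H](C(C)=C)[C@]1(C)C=C | intermediate
14 | (5S,10S)-hydroxy ynone: HOCH2(C6)–C5H(isopropenyl)–C10(CH3)(vinyl)–C9(=O)–C8≡C7–CH2CH2OPMB | OC[C@@H](C(C)=C)[C@](C)(C=C)C(=O)C#CCCOCc1ccc(OC)cc1 | intermediate
15 | (5S,9S,10S)-ynediol: 14 with C9 reduced to the (S)-carbinol | OC[C@@H](C(C)=C)[C@](C)(C=C)[C@H](O)C#CCCOCc1ccc(OC)cc1 | intermediate
16 | (5S,9S,10S)-bis-TBS ether of 15 | CC(C)(C)[Si](C)(C)OC[C@@H](C(C)=C)[C@](C)(C=C)[C@H](O[Si](C)(C)C(C)(C)C)C#CCCOCc1ccc(OC)cc1 | intermediate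
17 | (5S,9S,10S)-primary alcohol: C6 CH2OH, C9 OTBS | OC[C@@H](C(C)=C)[C@](C)(C=C)[C@H](O[Si](C)(C)C(C)(C)C)C#CCCOCc1ccc(OC)cc1 | intermediate
18 | (5S,9S,10S)-aldehyde: C6 CHO, C9 OTBS | O=C[C@@H](C(C)=C)[C@](C)(C=C)[C@H](O[Si](C)(C)C(C)(C)C)C#CCCOCc1ccc(OC)cc1 | intermediate
19 | methyl hemiacetal of 18 (not isolated) | COC(O)[C@@H](C(C)=C)[C@](C)(C=C)[C@H](O[Si](C)(C)C(C)(C)C)C#CCCOCc1ccc(OC)cc1 | intermediate
20 | key-step precursor: (3S,4S,5S,6Z)-5-(TBS-oxy)-4-ethenyl-2-methoxy-6-[3-(PMB-oxy)propylidene]-4-methyl-3-(prop-1-en-2-yl)oxane, anomer mixture at C2 (= C6) | COC1O/C(=C\CCOCc2ccc(OC)cc2)[C@@H](O[Si](C)(C)C(C)(C)C)[C@@](C)(C=C)[C@@H]1C(C)=C | intermediate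
21 | α-mercurio keto aldehyde: C6 CHO, C8 ketone, C7–HgOCOCF3 (not isolated) | O=C[C@@H](C(C)=C)[C@](C)(C=C)[C@H](O[Si](C)(C)C(C)(C)C)C(=O)C(CCOCc1ccc(OC)cc1)[Hg]OC(=O)C(F)(F)F | intermediate
22 | key-step product: (5S,6S,7S,9S,10S)-cyclohexanone with C8 ketone, 6β-OH, 7β-CH2CH2OPMB, 5β-isopropenyl, 10β-methyl/10α-vinyl, 9α-OTBS | O=C1[C@@H](CCOCc2ccc(OC)cc2)[C@@H](O)[C@@H](C(C)=C)[C@](C)(C=C)[C@@H]1O[Si](C)(C)C(C)(C)C | intermediate
23 | tetramethylammonium C6-alkoxy(diacetoxy)hydridoborate of 22 (not isolated) | O=C1[C@@H](CCOCc2ccc(OC)cc2)[C@@H](O[BH-](OC(C)=O)OC(C)=O)[C@@H](C(C)=C)[C@](C)(C=C)[C@@H]1O[Si](C)(C)C(C)(C)C.C[N+](C)(C)C | intermediate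
24 | (5S,6S,7S,8R,9S,10S)-6β,8α-diol | O[C@@H]1[C@@H](CCOCc2ccc(OC)cc2)[C@@H](O)[C@@H](C(C)=C)[C@](C)(C=C)[C@@H]1O[Si](C)(C)C(C)(C)C | intermediate
25 | C8 triethylsilyl ether of 24 (C6 OH free) | CC[Si](CC)(CC)O[C@@H]1[C@@H](CCOCc2ccc(OC)cc2)[C@@H](O)[C@@H](C(C)=C)[C@](C)(C=C)[C@@H]1O[Si](C)(C)C(C)(C)C | intermediate
26 | angelic acid, (Z)-2-methylbut-2-enoic acid | C/C=C(/C)C(=O)O | starting material
27 | (Z)-2-methylbut-2-enoic 2,4,6-trichlorobenzoic anhydride (not isolated) | C/C=C(/C)C(=O)OC(=O)c1c(Cl)cc(Cl)cc1Cl | intermediate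
28 | C6 angelate: C8 OTES, C9 OTBS, C12 OPMB | CC[Si](CC)(CC)O[C@@H]1[C@@H](CCOCc2ccc(OC)cc2)[C@@H](OC(=O)/C(C)=C\C)[C@@H](C(C)=C)[C@](C)(C=C)[C@@H]1O[Si](C)(C)C(C)(C)C | intermediate
29 | C12 primary alcohol of 28 | CC[Si](CC)(CC)O[C@@H]1[C@@H](CCO)[C@@H](OC(=O)/C(C)=C\C)[C@@H](C(C)=C)[C@](C)(C=C)[C@@H]1O[Si](C)(C)C(C)(C)C | intermediate
30 | C12 aldehyde | CC[Si](CC)(CC)O[C@@H]1[C@@H](CC=O)[C@@H](OC(=O)/C(C)=C\C)[C@@H](C(C)=C)[C@](C)(C=C)[C@@H]1O[Si](C)(C)C(C)(C)C | intermediate
31 | Mannich base: C11 bearing CH2NMe2 (not isolated) | CC[Si](CC)(CC)O[C@@H]1[C@@H](C(CN(C)C)C=O)[C@@H](OC(=O)/C(C)=C\C)[C@@H](C(C)=C)[C@](C)(C=C)[C@@H]1O[Si](C)(C)C(C)(C)C | intermediate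
32 | α-methylene aldehyde: C11=C13, C12 CHO | CC[Si](CC)(CC)O[C@@H]1[C@@H](C(=C)C=O)[C@@H](OC(=O)/C(C)=C\C)[C@@H](C(C)=C)[C@](C)(C=C)[C@@H]1O[Si](C)(C)C(C)(C)C | intermediate
33 | acrylic acid: C11=C13, C12 CO2H | CC[Si](CC)(CC)O[C@@H]1[C@@H](C(=C)C(=O)O)[C@@H](OC(=O)/C(C)=C\C)[C@@H](C(C)=C)[C@](C)(C=C)[C@@H]1O[Si](C)(C)C(C)(C)C | intermediate
34 | 8α,9α-dihydroxy acrylic acid (not isolated) | O[C@@H]1[C@@H](C(=C)C(=O)O)[C@@H](OC(=O)/C(C)=C\C)[C@@H](C(C)=C)[C@](C)(C=C)[C@@H]1O | intermediate
35 | (5S,6S,7S,8R,9S,10S)-α-methylene γ-lactone: 9α-OH, 6β-angelate, isopropenyl and vinyl intact | C=C1C(=O)O[C@@H]2[C@@H]1[C@@H](OC(=O)/C(C)=C\C)[C@@H](C(C)=C)[C@](C)(C=C)[C@@H]2O | intermediate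
36 | C15 allylic alcohol: C4(=C3)–CH2OH | C=C1C(=O)O[C@@H]2[C@@H]1[C@@H](OC(=O)/C(C)=C\C)[C@@H](C(=C)CO)[C@](C)(C=C)[C@@H]2O | intermediate
37 | C15 enal: C4(=C3)–CHO, C1=C2 vinyl intact | C=C1C(=O)O[C@@H]2[C@@H]1[C@@H](OC(=O)/C(C)=C\C)[C@@H](C(=C)C=O)[C@](C)(C=C)[C@@H]2O | intermediate
38 | CNP0113462.3, (1R,5R,6S,7S,8R,9S,10S) in the labels used here | C=C1C(=O)O[C@@H]2[C@@H]1[C@@H](OC(=O)/C(C)=C\C)[C@@H](C(=C)C=O)[C@](C)([C@@H]1CO1)[C@@H]2O | target

Total step count: 23. Longest linear sequence: 22 steps (steps 1–4 and 6–23; step 5 is the side branch).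

Steps most likely to fail

Step 12. The catalyst may be drained by reversible oxymercuration of the isopropenyl group, or the aldol may show poor facial selectivity at C6 because the axial approach is opposed by the syn-axial C10 methyl. The fallback sets out from 20. N-Iodosuccinimide in MeCN/H2O at −20 °C iodohydrates the enol ether and unmasks the aldehyde to give α-iodo keto aldehyde F1. SmI2 in THF at −78 °C then forms the samarium enolate specifically at C7, and a chelated Reformatsky-type aldol closes the ring, coming back to the route at 22.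

Step 11. The hemiacetal may attack the distal alkyne carbon (seven-membered ring), or a second methanol may add to the enol ether once formed. The fallback sets out from 18. NaClO2/NaH2PO4 oxidation gives alkynoic acid F2. Ph3PAuCl/AgOTf in CH2Cl2 cycloisomerises it 6-exo-dig to enol lactone F3. i-Bu2AlH in CH2Cl2 at −78 °C reduces the lactone carbonyl; the aluminate collapses to the C6 aldehyde and the C7 aluminium enolate, which close by aldol addition. This bypasses 20 and comes back to the route at 22.

Step 15. Acylation of the hindered axial C6 hydroxyl may be sluggish, and forcing conditions may isomerise the Z-enoate. The fallback sets out from 25. DCC/DMAP esterification with 2-[bis(2,2,2-trifluoroethoxy)phosphoryl]propanoic acid gives phosphonate ester F4. Still–Gennari olefination with acetaldehyde (KN(SiMe3)2, 18-crown-6, THF, −78 °C) then builds the Z-configured 2-methylbut-2-enoate on the oxygen, coming back to the route at 28.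

Further compounds
F1 | step 12 | α-iodo keto aldehyde: C6 CHO, C8 ketone, C7–I (epimers at C7) | O=C[C@@H](C(C)=C)[C@](C)(C=C)[C@H](O[Si](C)(C)C(C)(C)C)C(=O)C(I)CCOCc1ccc(OC)cc1
F2 | step 11 | alkynoic acid: C6 CO2H, C9 OTBS, C8≡C7 | OC(=O)[C@@H](C(C)=C)[C@](C)(C=C)[C@H](O[Si](C)(C)C(C)(C)C)C#CCCOCc1ccc(OC)cc1
F3 | step 11 | Z-enol lactone: 6-alkylidene oxan-2-one with C6 carbonyl and ring O on C8 | O=C1O/C(=C\CCOCc2ccc(OC)cc2)[C@@H](O[Si](C)(C)C(C)(C)C)[C@@](C)(C=C)[C@@H]1C(C)=C
F4 | step 15 | C6 2-[bis(2,2,2-trifluoroethoxy)phosphoryl]propanoate of 25 | CC[Si](CC)(CC)O[C@@H]1[C@@H](CCOCc2ccc(OC)cc2)[C@@H](OC(=O)C(C)P(=O)(OCC(F)(F)F)OCC(F)(F)F)[C@@H](C(C)=C)[C@](C)(C=C)[C@@H]1O[Si](C)(C)C(C)(C)C
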